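**Strategy.** Ring A is read as a ring-expanded cyclohexane-1,3-dione (numbering: C1 acetoxy carbon, C3 lactone carbonyl, C4 CMe2, C5 and C10 the A/B fusion carbons). A C1 ketone acidifies both C10 and C2, and a C3 ester activates C5 through a C4=C5 bond. The key step, a base-mediated Michael–Claisen bicyclisation of a carvone-derived ring C cyclohexene bearing a 3-oxobutan-2-yl arm at C9 and an (E)-2-methylpent-2-enoate arm at C8, therefore closes ring B (C5–C10) and ring A (C2–C3) and sets C5 and C10. Baeyer–Villiger insertion of oxygen between C3 and C4, then asymmetric allylation and cationic lactonisation, complete rings A, D and E.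

Key step: step 10

Remark (numbering): C1 (CHOAc), C2, C3 (ring A lactone C=O), C4 (CMe2), C5–C10 (ring B, methyls on C8 and C10), C11, C12=C13 (methyl on C13), C14 (spiro carbon bearing the ring D lactone oxygen), C15 (ring D CH2), C16 (spiro carbon of rings D and E), C17/C18 (furanone C=C), C19 (furanone C=O), C20 (ring D C=O). With this numbering the target is 1R,5S,8S,9S,10S,14R,16R.

Remark (assumption): the (S,S) ligand antipode in step 18 is assigned by analogy with carbocyclic 2-alkoxycarbonyl ketones; if a model furanone shows the opposite sense, the mirror-image ligand is used.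

**Step 1**
Reactants: 1 (R)-(−)-carvone
Product: 3 6-methylcarvone as a C8 epimer mixture, via lithium dienolate 2 (not isolated)
Conditions: LiN(iPr)2, THF, −78 °C; MeI, −78 → 0 °C
Reagents that add atoms: iodomethane, CI
Why: Kinetic α′-deprotonation of the cross-conjugated enone and C-methylation of the lithium dienolate (enolate alkylation); the C8 epimer mixture is immaterial because C8 is enolised again in step 2.

**Step 2**
Reactants: 3 6-methylcarvone
Product: 5 (5S,6S)-6-allyl-2,6-dimethyl-5-(prop-1-en-2-yl)cyclohex-2-en-1-one (allyl trans to isopropenyl), via lithium enolate 4 (not isolated)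
Conditions: LiN(iPr)2, THF, −78 °C; allyl bromide, DMPU, −78 °C → rt
Reagents that add atoms: allyl bromide, C=CCBr
Why: Enolate alkylation in which allyl bromide approaches C8 anti to the neighbouring isopropenyl group, so the quaternary centre forms with the allyl (C7) trans and the methyl cis to the C9 substituent, as required for the B/C trans fusion.

**Step 3**
Reactants: 5 allyl methyl carvone
Product: 7 enol triflate (C13=C14, OTf on C14), via lithium enolate 6 (not isolated)
Conditions: LiBH(s-Bu)3, THF, −78 °C; N-(5-chloropyridin-2-yl)bis(trifluoromethanesulfonimide), −78 → 0 °C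
Reagents that add atoms: N-(5-chloropyridin-2-yl)bis(trifluoromethanesulfonimide), O=S(=O)(N(c1ccc(Cl)cn1)S(=O)(=O)C(F)(F)F)C(F)(F)F
Why: Conjugate hydride reduction of the β-unsubstituted enone gives the tetrasubstituted C13=C14 enolate regiospecifically and the N-aryl triflimide O-sulfonylates it (reductive enol triflation).

**Step 4**
Reactants: 7 enol triflate
Product: 8 methyl cyclohexene-1-carboxylate (ester carbon = C15)
Conditions: Pd(OAc)2 (5 mol %), dppp, CO (1 atm), Et3N, MeOH/DMF, 70 °C
Reagents that add atoms: carbon monoxide, [C-]#[O+]; methanol, CO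
Why: Palladium-catalysed methoxycarbonylation of the alkenyl triflate, in which excess methanol intercepts the acylpalladium before it can insert a pendant alkene; the hindered tetrasubstituted enoate then serves as a masked, electron-poor form of the C13=C14–C15 allyl unit.

**Step 5**
Reactants: 8 methyl ester
Product: 10 diol (C5-OH and C1-OH; C10 epimer mixture), via bis(9-BBN) adduct 9 (not isolated)
Conditions: 9-BBN (3 equiv), THF, 0 °C → rt; then H2O2, NaOH (aq), 0 °C
Reagents that add atoms: hydrogen peroxide, OO
Why: Anti-Markovnikov hydroboration–oxidation of the two terminal alkenes only (the tetrasubstituted enoate is inert to 9-BBN); the new C10 centre forms unselectively, which is harmless because it is planarised in step 10.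

**Step 6**
Reactants: 10 diol
Product: 11 dialdehyde
Conditions: (COCl)2, DMSO, CH2Cl2, −78 °C; Et3N, −78 → 0 °C
Reagents that add atoms: none
Why: Swern oxidation of both primary alcohols without touching the ester.

**Step 7**
Reactants: 11 dialdehyde
Product: 12 (E)-enoate aldehyde
Conditions: Ph3P=C(CH3)CO2Me (1.05 equiv), CH2Cl2, 0 °C → rt
Reagents that add atoms: methyl 2-(triphenyl-λ5-phosphanylidene)propanoate, COC(=O)C(C)=P(c1ccccc1)(c1ccccc1)c1ccccc1
Why: Wittig olefination with a stabilised α-methyl ylide, which should react at the unbranched C5 aldehyde far faster than at the α-branched, ring-shielded C1 aldehyde and gives the (E)-enoate.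

**Step 8**
Reactants: 12 enoate aldehyde
Product: 13 secondary alcohol (carbinol epimers)
Conditions: MeMgBr (1.1 equiv), THF, −78 °C; then aq. NH4Cl
Reagents that add atoms: methylmagnesium bromide, C[Mg]Br
Why: Grignard 1,2-addition to the aldehyde, which at −78 °C is much faster than attack on either conjugated ester; the carbinol configuration is irrelevant.

**Step 9**
Reactants: 13 secondary alcohol
Product: 14 methyl ketone (cyclisation precursor)
Conditions: Dess–Martin periodinane, CH2Cl2, rt
Reagents that add atoms: none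
Why: Dess–Martin oxidation of the secondary alcohol to the methyl ketone.

**Step 10**
Reactants: 14 methyl ketone
Product: 16 tricyclic A/B/C 1,3-dione (trans-fused; C4 epimers; largely enolised), via Michael adduct 15 (not isolated)
Conditions: KOtBu (2.5 equiv), t-BuOH/THF, 0 → 50 °C; then 1 M HCl
Reagents that add atoms: none
Why: KOtBu equilibrates the ketone enolates; the more substituted C10 enolate adds 6-exo-trig to C5 of the (E)-enoate (intramolecular Michael addition, closing ring B), proton transfer gives the C2 enolate, and this attacks the C3 ester 6-exo-trig (Claisen/Dieckmann condensation, closing ring A), the sequence being driven by irreversible deprotonation of the 1,3-dione. The closest known reaction type is the consecutive Michael–Claisen [3+3] synthesis of cyclohexane-1,3-diones from ketones and α,β-unsaturated esters. C10 is controlled by A(1,3) strain in the tetrasubstituted enolate (H9 eclipses the enolate plane) together with the C8 tether, so its methyl ends up trans-diaxial to H9 and syn to the C8 methyl; C5 is controlled by a chair transition state with the enoate equatorial, and since the Michael step is reversible only this trans adduct is drained by the ring A closure. The step needs enolate and acceptor selectivity: the C2 enolate could reach C5 only through an eight-membered ring, and the ring C ester is a C8-shielded tetrasubstituted enoate whose closures (five-membered from C10, reversible for lack of an acidic proton; seven-membered from C2) are slower. C4 forms as a mixture, which is irrelevant because it becomes the gem-dimethyl carbon.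

**Step 11**
Reactants: 16 1,3-dione
Product: 17 vinylogous ester (3-methoxy-2-en-1-one)
Conditions: HC(OMe)3, MeOH, TsOH (cat.), rt → 40 °C
Reagents that add atoms: trimethyl orthoformate, COC(OC)OC
Why: Acid-catalysed enol etherification of the 1,3-dione (vinylogous ester formation) under thermodynamic control, which places the methoxy group at C3, away from quaternary C10, as with 4,4-disubstituted cyclohexane-1,3-diones.

**Step 12**
Reactants: 17 vinylogous ester
Product: 19 1-en-3-one with C15 allylic alcohol, via hydroxy enol ether 18 (not isolated)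
Conditions: i-Bu2AlH (5 equiv), CH2Cl2, −78 → 0 °C; then 1 M HCl, THF, rt
Reagents that add atoms: water, O
Why: Stork–Danheiser transposition, in which hydride adds 1,2 to the vinylogous ester carbonyl and acid hydrolysis with loss of water gives the C1=C2–C3=O enone, while the same hydride reduces the ring C ester to the C15 allylic alcohol.

**Step 13**
Reactants: 19 enone alcohol
Product: 21 4,4-dimethyl enone, via dilithium enolate alkoxide 20 (not isolated)
Conditions: LiN(iPr)2 (2.3 equiv), THF, −78 °C; MeI (1.2 equiv), −78 → −20 °C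
Reagents that add atoms: iodomethane, CI
Why: Kinetic α′-enolate methylation at C4, the only enolisable position of the enone (C10 is quaternary); the lithium alkoxide at C15 is not methylated at low temperature.

**Step 14**
Reactants: 21 4,4-dimethyl enone
Product: 23 1-hydroxy-3-ketone (OH trans to the C10 methyl), via C1 pinacol boronate 22 (not isolated)
Conditions: CuCl (5 mol %), NaOtBu, DPEphos, B2pin2, MeOH, THF, rt; then NaBO3·4H2O, THF/H2O, rt
Reagents that add atoms: sodium perborate, [Na+].[O-]B1OO1
Why: Copper-catalysed conjugate borylation followed by stereoretentive C–B oxidation; the boryl-copper species adds to C1 on the face anti to the axial C10 methyl, which sets the C1 oxygen trans to that methyl (1R).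

**Step 15**
Reactants: 23 hydroxy ketone
Product: 24 bis-acetate (C1-OAc and C15-OAc)
Conditions: Ac2O, pyridine, DMAP (cat.), CH2Cl2, 0 °C → rt
Reagents that add atoms: acetic anhydride, CC(=O)OC(C)=O
Why: Acetylation of both hydroxyls, which installs the C1 acetate of the target and turns C15 into the allylic leaving group for step 18.

**Step 16**
Reactants: 24 bis-acetate ketone
Product: 25 ring A ε-lactone
Conditions: Me3SiOOSiMe3, SnCl4 (20 mol %), trans-cyclohexane-1,2-diamine (20 mol %), 4 Å MS, CH2Cl2, 0 °C → rt
Reagents that add atoms: bis(trimethylsilyl) peroxide, C[Si](C)(C)OO[Si](C)(C)C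
Why: Baeyer–Villiger oxidation with a silyl peroxide and a Lewis acid, a reagent pair that adds to ketones but does not epoxidise alkenes; the quaternary C4 migrates so oxygen enters between C3 and C4.

**Step 17**
Reactants: 26 tert-butyl glycolate; 27 ethyl 2-methylbuta-2,3-dienoate
Product: 29 tert-butyl 3-hydroxy-4,5-dimethylfuran-2-carboxylate, via enol ether diester 28 (not isolated)
Conditions: NaH (2.2 equiv), THF, 0 °C → rt; then AcOH
Reagents that add atoms: none
Why: Oxa-Michael addition of the glycolate alkoxide to the central allene carbon and Dieckmann condensation of the resulting α-alkoxy ester carbanion onto the ethyl ester; aromatisation to the 3-hydroxyfuran drives the sequence.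

**Step 18**
Reactants: 25 allylic acetate lactone; 29 hydroxyfuran ester
Product: 30 C15–C16 coupled furanone tert-butyl ester (16R)
Conditions: Pd2(dba)3·CHCl3 (2.5 mol %), (S,S)-N,N′-(cyclohexane-1,2-diyl)bis[2-(diphenylphosphino)benzamide] (7.5 mol %), N,N,N′,N′-tetramethylguanidine, toluene, 0 °C → rt
Reagents that add atoms: none
Why: Tsuji–Trost asymmetric allylic alkylation of a cyclic β-keto ester, in which zerovalent palladium ionises only the allylic acetate, the stabilised carbon nucleophile attacks the unsubstituted C15 terminus (dearomatising C-allylation), and the chiral diphosphine pocket selects the enolate face to set C16 (R) by catalyst control.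

**Step 19**
Reactants: 30 furanone tert-butyl ester
Product: 31 C12 allylic alcohol (C12 epimers)
Conditions: SeO2 (0.5 equiv), t-BuOOH, CH2Cl2, rt
Reagents that add atoms: tert-butyl hydroperoxide, CC(C)(C)OO
Why: SeO2 allylic hydroxylation (ene reaction then [2,3]-sigmatropic shift) at the ring methylene C12, favoured over the C13 methyl (CH2 before CH3) and over C15, which is shielded by quaternary C16; the C12 configuration is irrelevant since C12 is ionised in step 20.

**Step 20**
Reactants: 31 C12 allylic alcohol
Product: 32 target CNP0131208.1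
Conditions: camphor-10-sulfonic acid (20 mol %), 4 Å MS, CH2Cl2, 0 °C
Reagents that add atoms: none
Why: Acid-catalysed ionisation to the C12–C13–C14 allyl cation and 5-exo capture at C14 by the tert-butyl ester carbonyl with loss of isobutene (SN1′ lactonisation); attack is axial and anti to the axial C8 methyl, which sets C14 (R) and leaves the C12=C13 double bond.

**Compound list**

1 | (R)-(−)-carvone | CC1=CC[C@H](CC1=O)C(C)=C | starting material
2 | lithium dienolate of 1 (C8=C14 enolate) | [Li]OC1=C[C@@H](CC=C1C)C(C)=C | intermediate (not isolated)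
3 | 6-methylcarvone, (5R)-2,6-dimethyl-5-(prop-1-en-2-yl)cyclohex-2-en-1-one, C8 epimers | CC1[C@@H](CC=C(C)C1=O)C(C)=C | intermediate
4 | lithium enolate of 3 | [Li]OC1=C(C)[C@@H](CC=C1C)C(C)=C | intermediate (not isolated)
5 | (5S,6S)-6-allyl-2,6-dimethyl-5-(prop-1-en-2-yl)cyclohex-2-en-1-one, allyl trans to isopropenyl | C=CC[C@@]1(C)[C@@H](CC=C(C)C1=O)C(C)=C | intermediate
6 | lithium C13=C14 enolate from conjugate reduction of 5 | C=CC[C@@]1(C)[C@@H](CCC(C)=C1O[Li])C(C)=C | intermediate (not isolated)
7 | 6-allyl-2,6-dimethyl-5-(prop-1-en-2-yl)cyclohex-1-en-1-yl triflate, C8/C9 as in 5 | C=CC[C@@]1(C)[C@@H](CCC(C)=C1OS(=O)(=O)C(F)(F)F)C(C)=C | intermediate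
8 | methyl 6-allyl-2,6-dimethyl-5-(prop-1-en-2-yl)cyclohex-1-ene-1-carboxylate, C8/C9 as in 5 | C=CC[C@@]1(C)[C@@H](CCC(C)=C1C(=O)OC)C(C)=C | intermediate
9 | bis(9-borabicyclo[3.3.1]nonan-9-yl) adduct of 8 (boron on C5 and C1) | C(B1C2CCCC1CCC2)CC[C@@]1(C)[C@@H](CCC(C)=C1C(=O)OC)C(C)CB1C2CCCC1CCC2 | intermediate (not isolated)
10 | methyl 6-(3-hydroxypropyl)-5-(1-hydroxypropan-2-yl)-2,6-dimethylcyclohex-1-ene-1-carboxylate, C10 epimers | OCCC[C@@]1(C)[C@@H](CCC(C)=C1C(=O)OC)C(C)CO | intermediate
11 | dialdehyde: 6-(3-oxopropyl)-5-(1-oxopropan-2-yl) analogue of 10 | O=CCC[C@@]1(C)[C@@H](CCC(C)=C1C(=O)OC)C(C)C=O | intermediate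
12 | (E)-enoate aldehyde: C8 arm CH2CH2CH=C(CH3)CO2Me, C9 arm CH(CH3)CHO | COC(=O)/C(C)=C/CC[C@@]1(C)[C@@H](CCC(C)=C1C(=O)OC)C(C)C=O | intermediate
13 | secondary alcohol: C9 arm CH(CH3)CH(OH)CH3 | COC(=O)/C(C)=C/CC[C@@]1(C)[C@@H](CCC(C)=C1C(=O)OC)C(C)C(C)O | intermediate
14 | methyl ketone: C9 arm 3-oxobutan-2-yl, C8 arm (E)-4-methoxycarbonylpent-3-enyl | COC(=O)/C(C)=C/CC[C@@]1(C)[C@@H](CCC(C)=C1C(=O)OC)C(C)C(C)=O | intermediate
15 | Michael adduct: trans-fused B/C bicycle with C10 (methyl, acetyl) and C5 CH(CH3)CO2Me | COC(=O)C(C)[C@H]2CC[C@@]3(C)[C@@H](CCC(C)=C3C(=O)OC)[C@]2(C)C(C)=O | intermediate (not isolated)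
16 | tricyclic 1,3-dione (C1 and C3 ketones, C4 H/CH3, A/B trans, ring C C13=C14 with CO2Me) | O=C1CC(=O)C(C)[C@H]2CC[C@@]3(C)[C@@H](CCC(C)=C3C(=O)OC)[C@@]21C | intermediate
17 | vinylogous ester: 3-methoxy-2-en-1-one | O=C1C=C(OC)C(C)[C@H]2CC[C@@]3(C)[C@@H](CCC(C)=C3C(=O)OC)[C@@]21C | intermediate
18 | 1-hydroxy-3-methoxy-2-ene with C15 CH2OH | OC1C=C(OC)C(C)[C@H]2CC[C@@]3(C)[C@@H](CCC(C)=C3CO)[C@@]21C | intermediate (not isolated)
19 | 1-en-3-one, C4 H/CH3, C15 CH2OH | C1=CC(=O)C(C)[C@H]2CC[C@@]3(C)[C@@H](CCC(C)=C3CO)[C@@]21C | intermediate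
20 | dilithium C3=C4 enolate / C15 alkoxide of 19 | C1=CC(O[Li])=C(C)[C@H]2CC[C@@]3(C)[C@@H](CCC(C)=C3CO[Li])[C@@]21C | intermediate (not isolated)
21 | 4,4-dimethyl-1-en-3-one, C15 CH2OH | C1=CC(=O)C(C)(C)[C@H]2CC[C@@]3(C)[C@@H](CCC(C)=C3CO)[C@@]21C | intermediate
22 | C1 pinacol boronate of the 3-ketone (boron trans to C10 methyl) | CC1(C)OB(OC1(C)C)[C@@H]1CC(=O)C(C)(C)[C@H]2CC[C@@]3(C)[C@@H](CCC(C)=C3CO)[C@@]21C | intermediate (not isolated)
23 | 1-hydroxy-4,4-dimethyl-3-ketone (OH trans to C10 methyl), C15 CH2OH | O[C@@H]1CC(=O)C(C)(C)[C@H]2CC[C@@]3(C)[C@@H](CCC(C)=C3CO)[C@@]21C | intermediate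
24 | bis-acetate of 23 | CC(=O)O[C@@H]1CC(=O)C(C)(C)[C@H]2CC[C@@]3(C)[C@@H](CCC(C)=C3COC(C)=O)[C@@]21C | intermediate
25 | ring A ε-lactone (O between C3 and C4), 1-OAc, C15 CH2OAc | CC(=O)O[C@@H]1CC(=O)OC(C)(C)[C@H]2CC[C@@]3(C)[C@@H](CCC(C)=C3COC(C)=O)[C@@]21C | intermediate
26 | tert-butyl glycolate | OCC(=O)OC(C)(C)C | starting material
27 | ethyl 2-methylbuta-2,3-dienoate | CCOC(=O)C(C)=C=C | starting material
28 | ethyl 3-(2-tert-butoxy-2-oxoethoxy)-2-methylbut-2-enoate | CCOC(=O)C(C)=C(C)OCC(=O)OC(C)(C)C | intermediate (not isolated)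
29 | tert-butyl 3-hydroxy-4,5-dimethylfuran-2-carboxylate | Cc1oc(C(=O)OC(C)(C)C)c(O)c1C | intermediate
30 | tert-butyl (R)-4,5-dimethyl-3-oxo-2,3-dihydrofuran-2-carboxylate C2-alkylated by C15 of the tricyclic lactone (16R) | CC(=O)O[C@@H]1CC(=O)OC(C)(C)[C@H]2CC[C@@]3(C)[C@@H](CCC(C)=C3C[C@]4(OC(C)=C(C)C4=O)C(=O)OC(C)(C)C)[C@@]21C | intermediate
31 | 12-hydroxy derivative of 30 (C12 epimers) | CC(=O)O[C@@H]1CC(=O)OC(C)(C)[C@H]2CC[C@@]3(C)[C@@H](CC(O)C(C)=C3C[C@]4(OC(C)=C(C)C4=O)C(=O)OC(C)(C)C)[C@@]21C | intermediate
32 | target CNP0131208.1 (1R,5S,8S,9S,10S,14R,16R) | CC(=O)O[C@@H]1CC(=O)OC(C)(C)[C@H]2CC[C@@]3(C)[C@@H](CC=C(C)[C@]34C[C@]3(OC(C)=C(C)C3=O)C(=O)O4)[C@@]21C | target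

**Step count.** Total: 20 steps. Longest linear sequence: 19 steps (steps 1–16 and 18–20); step 17 is a one-step branch.

**Three steps most likely to fail**

Step 16 (Baeyer–Villiger oxidation). Oxygen transfer to the electron-rich tetrasubstituted C13=C14 alkene, or Lewis-acid ionisation of the allylic acetate, may outrun peroxide addition to the hindered C3 ketone. The fallback sets out from 24 and accepts the epoxidation: excess mCPBA with NaHCO3 in CH2Cl2 should carry out the Baeyer–Villiger oxidation and epoxidise ring C, giving the 13,14-epoxy lactone F1. Deoxygenation of the tetrasubstituted epoxide with NaI and (CF3CO)2O in MeCN/THF at 0 °C should then restore the alkene, and the route is rejoined at 25.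

Step 18 (asymmetric allylic alkylation). Ionisation of the hindered 1,1,2-trisubstituted allyl acetate may be slow, the hydroxyfuran may react at oxygen instead of carbon, and catalyst control at C16 may be eroded. The fallback sets out from 25 and replaces the palladium chemistry by a chiral ion-pair SN2 alkylation. Lipase-catalysed butanolysis (Candida antarctica lipase B, n-BuOH, MTBE) should remove only the primary allylic acetate, giving the C15 allylic alcohol F2. CBr4/PPh3 should convert it to the C15 allylic bromide F3. Phase-transfer C-alkylation of 29 with F3 (C2-symmetric binaphthyl-derived spiro quaternary ammonium bromide, solid K2CO3, toluene, 0 °C) should then set C16 and rejoin the route at 30.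

Step 19 (allylic hydroxylation). Oxidation may go to the C13 methyl or to C15 instead of C12, or run on to the enone. The fallback sets out from 30 and places oxygen directly on C14 by a Schenck ene reaction (O2, tetraphenylporphyrin, visible light, CH2Cl2, −20 °C). Singlet oxygen should add on the face anti to the C8 methyl and abstract the axial H12, giving the C14 hydroperoxide F4. PPh3 should reduce it to the C14 tertiary allylic alcohol F5. Camphor-10-sulfonic acid in CH2Cl2 should close the ring D lactone onto the tert-butyl ester, and the route is rejoined at 32.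

**Further compounds**

F1 | step 16 | 13,14-epoxide of lactone 25 | CC(=O)O[C@@H]1CC(=O)OC(C)(C)[C@H]2CC[C@@]3(C)[C@@H](CCC4(C)OC34COC(C)=O)[C@@]21C
F2 | step 18 | C15 allylic alcohol of lactone 25 (1-acetate kept) | CC(=O)O[C@@H]1CC(=O)OC(C)(C)[C@H]2CC[C@@]3(C)[C@@H](CCC(C)=C3CO)[C@@]21C
F3 | step 18 | C15 allylic bromide | CC(=O)O[C@@H]1CC(=O)OC(C)(C)[C@H]2CC[C@@]3(C)[C@@H](CCC(C)=C3CBr)[C@@]21C
F4 | step 19 | C14 hydroperoxide with C12=C13 | CC(=O)O[C@@H]1CC(=O)OC(C)(C)[C@H]2CC[C@@]3(C)[C@@H](CC=C(C)[C@]3(OO)C[C@]4(OC(C)=C(C)C4=O)C(=O)OC(C)(C)C)[C@@]21C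
F5 | step 19 | C14 tertiary allylic alcohol with C12=C13 | CC(=O)O[C@@H]1CC(=O)OC(C)(C)[C@H]2CC[C@@]3(C)[C@@H](CC=C(C)[C@]3(O)C[C@]4(OC(C)=C(C)C4=O)C(=O)OC(C)(C)C)[C@@]21C
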